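**Assumption:** atom labels follow briarane numbering (C1 = quaternary ring-fusion carbon, C15 its methyl, C19 = lactone carbonyl; β = the face of C15), and but-2-ynoyl chloride, vinylmagnesium chloride and prop-1-ynylmagnesium bromide are bought as such.

## Retrosynthetic overview

1. Target ⇐ one bicyclic 14β-alcohol: 11β,12β-oxirane by a bromohydrin, then C14 inverted by oxidation, equatorial hydride delivery and acetylation in the flask.
2. Key disconnection C1–C10: transannular radical cyclisation of a 14-membered epoxy-cembranolide (Cp2TiCl opens the epoxide to the tertiary C1 radical, which adds 1,6 to the dienyl butenolide). The six- and ten-membered rings form together in this step.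
3. Macrocycle ⇐ intramolecular Heck reaction (C10–C11). Its open form ⇐ Sharpless epoxidation and Mitsunobu butanoylation of an allylic alcohol made by asymmetric alkenylzinc addition (C1–C2) of an iodo-enyne to a butenolide aldehyde.
4. Butenolide aldehyde ⇐ vinylmagnesiation/carboxylation of a propargylic alcohol ⇐ carbocupration of propyne (sets 5Z) and ynone reduction (sets C7). Iodo-enyne ⇐ but-2-yn-1-ol and a propynyl Grignard reagent.
5. Ring order: butenolide → 14-membered carbocycle → six- and ten-membered rings (one step) → oxirane.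

## Route

Step 1
Reactants: 1 2-(2-bromoethyl)-1,3-dioxolane; 2 propyne; 3 but-2-ynoyl chloride
Product: 7 (Z)-8-(1,3-dioxolan-2-yl)-6-methyloct-5-en-2-yn-4-one, via Grignard reagent 4 (not isolated), via alkylcopper 5 (not isolated), via alkenylcopper 6 (not isolated)
Conditions: Mg, THF, 25 °C; CuBr·SMe2 (1.0 equiv), Et2O/Me2S, −45 °C; propyne, −25 °C, 2 h; then 3, Pd(PPh3)4 (3 mol%), −20 → 0 °C
Reagents that add atoms: none
Why: Normant carbocupration adds the alkylcopper syn across propyne with copper on the terminal carbon, which fixes the (Z)-trisubstituted C5=C6 alkene (C4 cis to C7), and the alkenylcopper is then acylated with retention by the acid chloride under Pd(PPh3)4 catalysis (zerovalent palladium).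

Step 2
Reactants: 7 (Z)-8-(1,3-dioxolan-2-yl)-6-methyloct-5-en-2-yn-4-one
Product: 8 (4R,5Z)-8-(1,3-dioxolan-2-yl)-6-methyloct-5-en-2-yn-4-ol
Conditions: (R)-Alpine-Borane [B-isopinocampheyl-9-BBN from (+)-α-pinene] (1.5 equiv), THF, 25 °C, 24 h; then HOCH2CH2NH2, Et2O, 0 °C
Reagents that add atoms: none
Why: Midland reduction of an alkynyl ketone, in which the slim alkyne takes the crowded position of the boat-like transition state so that hydride reaches one carbonyl face and sets C7 as (R), the same sense as 1-octyn-3-one giving (R)-1-octyn-3-ol.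

Step 3
Reactants: 8 (4R,5Z)-8-(1,3-dioxolan-2-yl)-6-methyloct-5-en-2-yn-4-ol; 9 vinylmagnesium chloride
Product: 12 (4Z)-4-methyl-5-[(2R)-4-methyl-5-oxo-3-vinyl-2,5-dihydrofuran-2-yl]pent-4-enal, via magnesium chelate 10 (not isolated), via butenolide acetal 11 (not isolated)
Conditions: 9 (4 equiv), CuI (10 mol%), THF, 0 → 45 °C; CO2 (gas), −20 → 25 °C; then 2 M HCl, THF, 25 °C, 4 h
Reagents that add atoms: carbon dioxide, O=C=O; water, O
Why: Hydroxyl-directed anti-carbomagnesiation of a propargylic alcohol (Duboudin–Fallis type) puts vinyl on C8 and magnesium on C17 in a five-membered chelate, carboxylation of the C–Mg bond and acid work-up close the α-methyl-β-vinyl butenolide without touching the C7–O bond (configuration retained), and the same aqueous acid cleaves the dioxolane.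

Step 4
Reactants: 13 but-2-yn-1-ol
Product: 15 (Z)-3-iodobut-2-en-1-ol, via cyclic alkenylaluminate 14 (not isolated)
Conditions: NaAlH2(OCH2CH2OMe)2 (1.5 equiv), THF, 0 → 25 °C; EtOAc; then I2, −78 → 0 °C
Reagents that add atoms: iodine, [I][I]
Why: trans-Hydroalumination of the propargylic alcohol through the cyclic alkoxyaluminate places aluminium on C3, and iodinolysis with retention gives the (Z)-iodoalkene that later becomes the 11Z alkene.

Step 5
Reactants: 15 (Z)-3-iodobut-2-en-1-ol
Product: 16 (Z)-1-bromo-3-iodobut-2-ene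
Conditions: CBr4 (1.2 equiv), PPh3 (1.25 equiv), CH2Cl2, 0 °C
Reagents that add atoms: tetrabromomethane, BrC(Br)(Br)Br
Why: Appel bromination, an SN2 displacement at the primary allylic carbon that leaves the alkene geometry and the vinyl iodide untouched.

Step 6
Reactants: 16 (Z)-1-bromo-3-iodobut-2-ene; 17 prop-1-yn-1-ylmagnesium bromide
Product: 18 (Z)-2-iodohept-2-en-5-yne
Conditions: 17 (1.3 equiv), CuBr·SMe2 (10 mol%), THF, −20 → 25 °C
Reagents that add atoms: none
Why: Copper-catalysed coupling of an alkynyl Grignard reagent with a primary allylic bromide at the unhindered α-carbon (the γ-carbon carries iodine and methyl) gives the skipped enyne, and the vinyl iodide does not exchange with an alkynylmagnesium reagent.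

Step 7
Reactants: 18 (Z)-2-iodohept-2-en-5-yne; 12 (4Z)-4-methyl-5-[(2R)-4-methyl-5-oxo-3-vinyl-2,5-dihydrofuran-2-yl]pent-4-enal
Product: 21 (5R)-5-[(1Z,5R,6E,9Z)-5-hydroxy-10-iodo-2,6-dimethylundeca-1,6,9-trien-1-yl]-3-methyl-4-vinylfuran-2(5H)-one, via alkenylzirconocene 19 (not isolated), via alkenylzinc 20 (not isolated)
Conditions: 18 (1.4 equiv), Cp2Zr(H)Cl (1.45 equiv), CH2Cl2, 25 °C, 1 h; Me2Zn, toluene, −65 °C; (−)-MIB (10 mol%); 12, −30 → 0 °C; aq NH4Cl
Reagents that add atoms: none
Why: Hydrozirconation, zinc transmetalation and catalytic asymmetric alkenylation (Wipf/Walsh type), in which syn Zr–H addition puts zirconium on the methyl-bearing alkyne carbon (about 9:1 after equilibration) to give the (E)-C14=C1 alkene, and the (−)-MIB zinc catalyst delivers the alkenyl group to the Si face of the aldehyde to set C2 as (R).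

Step 8
Reactants: 21 (5R)-5-[(1Z,5R,6E,9Z)-5-hydroxy-10-iodo-2,6-dimethylundeca-1,6,9-trien-1-yl]-3-methyl-4-vinylfuran-2(5H)-one
Product: 22 erythro epoxy alcohol: 21 with a trans-1,14-epoxide, (2R)-carbinol, C14 (R)
Conditions: Ti(OiPr)4 (0.3 equiv), D-(−)-DIPT (0.36 equiv), t-BuOOH (2 equiv, decane), 4 Å MS, CH2Cl2, −20 °C
Reagents that add atoms: tert-butyl hydroperoxide, CC(C)(C)OO
Why: Sharpless asymmetric epoxidation of a secondary allylic alcohol in the matched sense, in which D-(−)-DIPT delivers oxygen to the alkene face that gives the erythro epoxy alcohol with C14 (R), leaves the other alkenes untouched and leaves behind any (2S) epimer from step 7.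

Step 9
Reactants: 22 erythro epoxy alcohol
Product: 23 threo epoxy butanoate: (2S)-butanoate, trans-1,14-epoxide with C14 (R), vinyl iodide and vinylbutenolide unchanged
Conditions: butanoic acid (3 equiv), PPh3 (3 equiv), DIAD (3 equiv), toluene, 0 → 25 °C
Reagents that add atoms: butanoic acid, CCCC(=O)O
Why: Mitsunobu esterification, an SN2 displacement of the activated C2 oxygen by butanoate that inverts C2 to (S) and installs the butanoate in one operation, giving the threo relationship needed for the key step.

Step 10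
Reactants: 23 threo epoxy butanoate
Product: 24 14-membered epoxy-cembranolide (1,10-seco-briarane): (2S)-butanoate, (7R)-butenolide, trans-1,14-epoxide with C14 (R), 5Z,9E,11Z
Conditions: Pd(OAc)2 (20 mol%), PPh3 (40 mol%), Ag2CO3 (1.5 equiv), MeCN, 0.002 M, 60 °C
Reagents that add atoms: none
Why: Intramolecular Heck macrocyclisation, in which oxidative addition into the vinyl iodide with retention, insertion at the terminal carbon of the electron-poor vinylbutenolide and syn β-hydride elimination give the (9E,11Z)-diene, while Ag2CO3 removes iodide and is too weak a base to epimerise C7.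

Step 11
Reactants: 24 14-membered epoxy-cembranolide
Product: 26 trans-fused bicyclic 14β-alcohol: (2S)-butanoate, (7R)-butenolide conjugated at C8=C17, C11=C12 alkene, C15 methyl β, H-10 α, 14β-OH, via deconjugated lactone 25 (not isolated)
Conditions: Cp2TiCl2 (0.3 equiv), Mn dust (4 equiv), 2,4,6-collidine·HCl (3 equiv), THF, 25 °C, 24 added over 4 h (final 0.005 M); aq NaH2PO4; then Et3N (0.5 equiv), CH2Cl2, 25 °C
Reagents that add atoms: none
Why: Proposed new method: Cp2TiCl (trivalent titanium, made in the flask) opens the trisubstituted epoxide by single-electron transfer to the tertiary C1 radical with the C14–O–Ti bond intact, this nucleophilic radical adds transannularly (6-exo, a 1,6-Giese addition) to C10 of the dienyl butenolide to form the C1–C10 bond and split the 14-membered ring into the six- and ten-membered rings, a second Cp2TiCl reduces the ester-stabilised C9 radical to a titanium dienolate that is protonated, and Et3N brings the alkene back into conjugation; a chair-like transition state with the bulky titanoxy group and both macrocycle arms (C2 and C9, s-trans diene) equatorial and the C15 methyl axial should give the trans ring fusion and the 14β-alcohol; the closest known reaction types are the Cp2TiCl-mediated transannular cyclisation of epoxygermacrolides to eudesmanolides and the Nugent–RajanBabu epoxide–acrylate radical addition.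

Step 12
Reactants: 26 trans-fused bicyclic 14β-alcohol
Product: 28 11β,12β-epoxy-14β-alcohol, via bromohydrin 27 (not isolated)
Conditions: NBS (1.1 equiv), THF/H2O 4:1, 0 °C, dark; then K2CO3 (3 equiv), 0 → 25 °C, 30 min
Reagents that add atoms: water, O
Why: Bromohydrin route to the epoxide on the face that direct epoxidation would avoid, in which bromonium forms on the open α face of the more electron-rich C11=C12 alkene (the β face is shielded by the axial C15 methyl, and C5=C6 is deactivated by the allylic lactone oxygen), water opens it at the tertiary C11 from the β face (Markovnikov, trans-diaxial), and the 11β-alkoxide closes onto C12 with inversion.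

Step 13
Reactants: 28 11β,12β-epoxy-14β-alcohol
Product: 29 11β,12β-epoxy-14-ketone
Conditions: Dess–Martin periodinane (1.5 equiv), NaHCO3, CH2Cl2, 0 → 25 °C
Reagents that add atoms: none
Why: Dess–Martin oxidation of the secondary alcohol under buffered conditions that leave the epoxide, both esters and the alkenes alone and do not enolise the new ketone towards the epoxide.

Step 14
Reactants: 29 11β,12β-epoxy-14-ketone
Product: 31 target CNP0220791.2 (1S,2S,5Z,7R,10R,11R,12S,14S): 14α-acetate, 2-butanoate, 11β,12β-epoxide, via lithium 14α-alkoxide 30 (not isolated)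
Conditions: LiBH(s-Bu)3 (1.2 equiv), THF, −78 °C; then Ac2O (6 equiv), DMAP (0.3 equiv), −78 → 0 °C; aq NH4Cl
Reagents that add atoms: acetic anhydride, CC(=O)OC(C)=O
Why: The bulky hydride attacks the C14 ketone along the equatorial trajectory because axial attack is blocked by the axial hydrogens on C10 and C12 (as in the reduction of 4,4-dimethyl-3-keto terpenoids to axial alcohols), which gives the axial 14α-alkoxide, and this is acetylated in the flask before the neighbouring C2 butanoate can migrate.

## Compound list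

1 | 2-(2-bromoethyl)-1,3-dioxolane | BrCCC1OCCO1 | starting material
2 | propyne | CC#C | starting material
3 | but-2-ynoyl chloride | CC#CC(Cl)=O | starting material
4 | [2-(1,3-dioxolan-2-yl)ethyl]magnesium bromide | Br[Mg]CCC1OCCO1 | intermediate
5 | [2-(1,3-dioxolan-2-yl)ethyl]copper (MgBr2 complex) | [Cu]CCC1OCCO1 | intermediate
6 | (Z)-[4-(1,3-dioxolan-2-yl)-2-methylbut-1-en-1-yl]copper | [Cu]/C=C(C)\CCC1OCCO1 | intermediate
7 | (Z)-8-(1,3-dioxolan-2-yl)-6-methyloct-5-en-2-yn-4-one | CC#CC(=O)/C=C(C)\CCC1OCCO1 | intermediate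
8 | (4R,5Z)-8-(1,3-dioxolan-2-yl)-6-methyloct-5-en-2-yn-4-ol | CC#C[C@H](O)/C=C(C)\CCC1OCCO1 | intermediate
9 | vinylmagnesium chloride | C=C[Mg]Cl | starting material
10 | cyclic alkenylmagnesium alkoxide (vinyl on C8, Mg on C17, O–Mg chelate, 7R) | C=CC1=C(C)[Mg]O[C@@H]1/C=C(C)\CCC1OCCO1 | intermediate
11 | (5R)-5-[(1Z)-4-(1,3-dioxolan-2-yl)-2-methylbut-1-en-1-yl]-3-methyl-4-vinylfuran-2(5H)-one | C=CC1=C(C)C(=O)O[C@@H]1/C=C(C)\CCC1OCCO1 | intermediate
12 | (4Z)-4-methyl-5-[(2R)-4-methyl-5-oxo-3-vinyl-2,5-dihydrofuran-2-yl]pent-4-enal | O=CCC/C(C)=C\[C@H]1OC(=O)C(C)=C1C=C | intermediate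
13 | but-2-yn-1-ol | CC#CCO | starting material
14 | sodium cyclic alkoxy(alkenyl)bis(2-methoxyethoxy)aluminate | CC1=CCO[Al-]1(OCCOC)OCCOC.[Na+] | intermediate
15 | (Z)-3-iodobut-2-en-1-ol | I/C(C)=C\CO | intermediate
16 | (Z)-1-bromo-3-iodobut-2-ene | I/C(C)=C\CBr | intermediate
17 | prop-1-yn-1-ylmagnesium bromide | CC#C[Mg]Br | starting material
18 | (Z)-2-iodohept-2-en-5-yne | I/C(C)=C\CC#CC | intermediate
19 | chloro[(2E,5Z)-6-iodohepta-2,5-dien-2-yl]zirconocene, Cp2Zr(Cl)R | I/C(C)=C\C/C=C(C)/[Zr](Cl)(C1C=CC=C1)C1C=CC=C1 | intermediate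
20 | [(2E,5Z)-6-iodohepta-2,5-dien-2-yl](methyl)zinc | I/C(C)=C\C/C=C(C)/[Zn]C | intermediate
21 | (5R)-5-[(1Z,5R,6E,9Z)-5-hydroxy-10-iodo-2,6-dimethylundeca-1,6,9-trien-1-yl]-3-methyl-4-vinylfuran-2(5H)-one | I/C(C)=C\C/C=C(C)/[C@H](O)CC/C(C)=C\[C@H]1OC(=O)C(C)=C1C=C | intermediate
22 | erythro epoxy alcohol: 21 with trans-1,14-epoxide, (2R)-OH, C14 (R), 7R | I/C(C)=C\C[C@H]1O[C@]1(C)[C@H](O)CC/C(C)=C\[C@H]2OC(=O)C(C)=C2C=C | intermediate
23 | threo epoxy butanoate: (2S)-butanoate, trans-1,14-epoxide, C14 (R), 7R | I/C(C)=C\C[C@H]1O[C@]1(C)[C@@H](OC(=O)CCC)CC/C(C)=C\[C@H]2OC(=O)C(C)=C2C=C | intermediate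
24 | 14-membered epoxy-cembranolide: (2S)-butanoate, 7R, trans-1,14-epoxide (C1 S, C14 R), 5Z,9E,11Z | CCCC(=O)O[C@H]1CC/C(C)=C\[C@H]2OC(=O)C(C)=C2/C=C/C(C)=C\C[C@H]3O[C@]13C | intermediate
25 | bicyclic β,γ-unsaturated lactone (C8=C9 alkene, H on C17, both C17 epimers), otherwise as 26 | CCCC(=O)O[C@H]1CC/C(C)=C\[C@H]2OC(=O)C(C)/C2=C/[C@H]2C(C)=CC[C@@H](O)[C@]12C | intermediate
26 | trans-fused bicyclic butenolide: (2S)-butanoate, 7R, C15 methyl β, H-10 α, C11=C12 alkene, 14β-OH | CCCC(=O)O[C@H]1CC/C(C)=C\[C@H]2OC(=O)C(C)=C2C[C@H]2C(C)=CC[C@@H](O)[C@]12C | intermediate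
27 | bromohydrin: 26 with 11β-OH and 12α-Br | CCCC(=O)O[C@H]1CC/C(C)=C\[C@H]2OC(=O)C(C)=C2C[C@H]2[C@@](C)(O)[C@H](Br)C[C@@H](O)[C@]12C | intermediate
28 | 11β,12β-epoxy-14β-alcohol | CCCC(=O)O[C@H]1CC/C(C)=C\[C@H]2OC(=O)C(C)=C2C[C@H]2[C@@]3(C)O[C@H]3C[C@@H](O)[C@]12C | intermediate
29 | 11β,12β-epoxy-14-ketone | CCCC(=O)O[C@H]1CC/C(C)=C\[C@H]2OC(=O)C(C)=C2C[C@H]2[C@@]3(C)O[C@H]3CC(=O)[C@]12C | intermediate
30 | lithium 14α-alkoxide of the 11β,12β-epoxide | CCCC(=O)O[C@H]1CC/C(C)=C\[C@H]2OC(=O)C(C)=C2C[C@H]2[C@@]3(C)O[C@H]3C[C@H](O[Li])[C@]12C | intermediate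
31 | CNP0220791.2: (1S,2S,5Z,7R,10R,11R,12S,14S)-14-acetoxy-2-butanoyloxy-11,12-epoxy briarane butenolide | CCCC(=O)O[C@H]1CC/C(C)=C\[C@H]2OC(=O)C(C)=C2C[C@H]2[C@@]3(C)O[C@H]3C[C@H](OC(C)=O)[C@]12C | target

## Step count and risks

Total step count: 14. Longest linear sequence: 11 steps (steps 1–3, then 7–14; the branch through steps 4–6 is equally long).

The three steps most likely to fail:

**Step 11 (transannular radical cyclisation).** The tertiary C1 radical may be trapped by Cp2TiCl and lose a β-hydrogen before it cyclises, or the titanoxy group may steer the fusion the wrong way. The fallback changes how the radical is made. It sets out from 24, which is isomerised on purpose with preformed Cp2TiCl (2.2 equiv, 0.2 M in THF, no acid) to the exo-methylene allylic alcohol F6 (C1=C15 methylene, free 14-OH, C14 unchanged). F6 is then treated with Fe(acac)3 and PhSiH3 in EtOH/ethylene glycol at 60 °C. Hydrogen-atom transfer to the methylene regenerates the same C1 radical, now with a small free hydroxyl on C14 and no trivalent titanium to intercept it. The 1,6-addition and reduction of the dienyl radical by the iron hydride cycle follow, and the route is rejoined at 26.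

**Step 10 (macrocyclic Heck reaction).** The 14-membered closure may lose to oligomerisation or to isomerisation of the (Z)-iodoalkene. The fallback makes the same C10–C11 bond intermolecularly and closes the ring elsewhere. It sets out from 12 and 18, which are joined under the same Pd(OAc)2/PPh3/Ag2CO3 conditions at 0.1 M to give the dienyl ynal F3. Nickel-catalysed reductive alkyne–aldehyde macrocyclisation (Ni(cod)2, IMes, Et3B, toluene, 0.005 M) then forms the C1–C2 bond at the methyl-bearing alkyne carbon and gives the macrocyclic allylic alcohol F4 as a mixture at C2. Sharpless epoxidation with D-(−)-DIPT converts only the (2R) epimer into the macrocyclic epoxy alcohol F5. Mitsunobu reaction with butanoic acid inverts C2, and the route is rejoined at 24.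

**Step 9 (Mitsunobu inversion).** The carbinol sits next to a fully substituted epoxide carbon and butanoic acid is a weak pronucleophile, so displacement may be slow or give elimination. The fallback replaces SN2 inversion by an oxidation–reduction pair. It sets out from 22, which is oxidised with Dess–Martin periodinane to the epoxy ketone F1. Catalyst-controlled reduction with (R)-CBS oxazaborolidine and BH3·SMe2 gives the threo (2S) epoxy alcohol F2. Acylation with butanoic anhydride, DMAP and pyridine rejoins the route at 23.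

## Further compounds

F1 | step 9 | epoxy ketone: 22 with C2 oxidised to the ketone | I/C(C)=C\C[C@H]1O[C@]1(C)C(=O)CC/C(C)=C\[C@H]2OC(=O)C(C)=C2C=C
F2 | step 9 | threo epoxy alcohol: (2S)-epimer of 22 | I/C(C)=C\C[C@H]1O[C@]1(C)[C@@H](O)CC/C(C)=C\[C@H]2OC(=O)C(C)=C2C=C
F3 | step 10 | dienyl ynal: 12 carrying the (1E,3Z)-3-methylocta-1,3-dien-6-ynyl chain on C8 | O=CCC/C(C)=C\[C@H]1OC(=O)C(C)=C1/C=C/C(C)=C\CC#CC
F4 | step 10 | macrocyclic allylic alcohol: 14-membered ring, (2R)-OH drawn, (E)-C1=C14 alkene, 5Z,9E,11Z | O[C@@H]1CC/C(C)=C\[C@H]2OC(=O)C(C)=C2/C=C/C(C)=C\C/C=C1\C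
F5 | step 10 | macrocyclic erythro epoxy alcohol: 24 with free (2R)-OH in place of the (2S)-butanoate | O[C@@H]1CC/C(C)=C\[C@H]2OC(=O)C(C)=C2/C=C/C(C)=C\C[C@H]3O[C@]13C
F6 | step 11 | exo-methylene allylic alcohol: 24 with C1=C15 methylene and free 14-OH | CCCC(=O)O[C@H]1CC/C(C)=C\[C@H]2OC(=O)C(C)=C2/C=C/C(C)=C\C[C@@H](O)C1=C
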